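Millimolar of product is the unit to reckon in here, not percent: the flasks differ in charge, and percent hides what each one actually made.

the same everywhere: gas 0.90 mM (held)
- summer: substrate 0.0061 M; run made earlier
- dawn: substrate 0.055 M; run made earlier
- ash: substrate 0.060 M; time 20 min
- oak: substrate 0.030 M; time 20 min
- cedar: substrate 0.020 M; time 20 min
- birch: substrate 0.080 M; time 20 min
- alder: substrate 0.040 M; time 20 min
- larch: substrate 0.012 M; time 20 min

| run | time / min | product / % | substrate / % |
|---|---|---|---|
| summer | 1.50 | 8.2 | 92.9 |
| summer | 2.50 | 14.1 | 86.3 |
| summer | 4.00 | 23.4 | 77.1 |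
| summer | 6.00 | 35.0 | 64.7 |
| summer | 8.00 | 45.7 | 54.3 |
| summer | 12.0 | 62.1 | 37.7 |
| summer | 20.0 | 79.0 | 21.4 |
| dawn | 1.50 | 1.6 | 98.4 |
| dawn | 2.50 | 2.2 | 97.8 |
| dawn | 4.00 | 3.6 | 95.3 |
| dawn | 6.00 | 5.7 | 94.3 |
| dawn | 8.00 | 7.6 | 91.6 |
| dawn | 12.0 | 10.8 | 88.1 |
| dawn | 20.0 | 17.5 | 81.2 |

(each reading ± 0.3 percentage points)

- the earlier runs were read with a standard deviation of 0.3 percentage points
- at the start none of the gas is in solution

* all flasks from highest to lowest amount of product, in percent of the substrate charged, at 20 min (ash / oak / cedar / birch / alder / larch)
* the amount of product, in percent of the substrate charged of the flask you put first, at 20 min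
* the amount of product, in percent of the substrate charged of the flask you put last, at 20 min

Dawn, charged at 0.055 M, holds 9.63 mM of product at 20 min, and its readings climb almost in a straight line, nearly zero order in substrate. If every flask made that amount, birch would stand at 12.0% and larch at 80.2%. Summer breaks this link: it makes 4.82 mM, half of dawn's amount, with 21.4% of its substrate still there. So the larch figure is the weak one.

To reforge it, let the rate thin out as [substrate]/(K + [substrate]). Added up over a run, this assumed rate gives a balance: the product made, plus K times the natural log of charged over remaining [substrate], comes out the same for any charge, with time and gas held. Subtracting summer's balance from dawn's gives a reading of K = 3.60 mM, and the balance then stands at 10.4 mM. Call this the twenty-minute supply: what a flask would make in 20 min with [substrate] far above K all the way.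

For larch, the full charge suggests 7.98 mM, which means a mean [substrate] near 8.01 mM, and that mean gives 7.16 mM, or 59.6%. Put back into the balance, this returns 10.4 mM, close to the supply. Birch gets 9.91 mM, or 12.4%. Your percentage falls from larch to birch as the charge rises, so you place cedar, oak, alder and ash between them in order of charge.

The forecast gives larch > cedar > oak > alder > ash > birch, with 57% (50% to 65%) for larch, lower than your figure, and 12.5% (11.3% to 13.5%) for birch, reasoning that “Percent conversion therefore falls as the substrate charge rises”.

The flasks give larch > cedar > oak > alder > ash > birch, with larch at 59.6% and birch at 12.5%.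

    substrate + partner ⇌ product + released group (K = 28.0, k = 370 M⁻¹ min⁻¹)
    2 substrate → homo dimer (k = 0.00780 M⁻¹ min⁻¹)
    gas ⇌ partner, rate k3*(csat - [partner]) (kL = 0.580 min⁻¹)

Left until 200 min, larch stands at 73.7%. A further flask, like larch but charged at 0.0072 M, holds 74.9% product and 25.0% substrate at 20 min. That is 5.39 mM of product, and with the same 3.60 mM in the log term its balance comes to 10.4 mM, beside a supply of 10.4 mM.

The numbers in the tables are simulated with made-up constants.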